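## Retrosynthetic overview
1. The end game forms no rings. O-acetylation, radical isopropylation at C13, arene → hydroxy-p-quinone oxidation and C6–C7 dehydrogenation lead back to an 11,12,14-trimethoxy tricyclic 19,20-lactone.
2. δ-Lactone: the C19(acyl)–O20 bond is closed by a C20 hydroxyl onto the 1,3-diaxial C19 ester, the pairing of C20-OH and C19 acid level presumed in the plant. This closure expels the chiral auxiliary, and the C3 ketone is removed in the same operation.
3. Rings A and B: C4–C5, then C10–C9, in one oxidative radical polyene cascade of an acyclic α-methyl β-keto ester that already carries the C19 and C20 oxygens. These are the same bonds, in the same order, as in the diterpene cyclase. An 8-phenylmenthyl ester sets C4, C5 and C10.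
4. Acyclic precursor: C3–C4 by crossed Claisen, C1–C2 by Johnson–Claisen (fixes the alkene geometry), C5–C10 by vinyllithium addition, C7–C8 by Heck.
5. Ring order: C (bought as the arene) → A → B (same flask) → lactone → ring C raised to the quinone.

Assumption: abietane numbering (C1–C20) is used for all compounds, acyclic ones included, and the facial bias of the 8-phenylmenthyl ester is taken from the usual stacked-phenyl model.

## Route

Step 1
Reactants: 1 aryl bromide 1-bromo-2,4,5-trimethoxybenzene; 2 allyl alcohol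
Product: 3 aldehyde 3-(2,4,5-trimethoxyphenyl)propanal
Conditions: Pd(OAc)2 (3 mol %), P(o-tol)3 (6 mol %), n-Bu4NCl, NaHCO3, DMF, 90 °C
Reagents that add atoms: none
Why: Heck arylation of allyl alcohol in which aryl-palladium adds to the terminal alkene carbon and β-hydride elimination toward the carbinol gives an enol that tautomerises to the aldehyde (C7–C8 bond), with no stereocentre formed.

Step 2
Reactants: 4 2-bromoprop-2-en-1-ol
Product: 5 silyl ether (2-bromoallyloxy)(tert-butyl)dimethylsilane
Conditions: TBSCl, imidazole, CH2Cl2, 0 °C to rt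
Reagents that add atoms: tert-butyldimethylsilyl chloride, CC(C)(C)[Si](C)(C)Cl
Why: Standard silylation masks the future C20 hydroxyl so that only the secondary alcohol made in step 3 can enter the Claisen rearrangement.

Step 3
Reactants: 5 silyl ether (2-bromoallyloxy)(tert-butyl)dimethylsilane; 3 aldehyde 3-(2,4,5-trimethoxyphenyl)propanal
Product: 7 racemic allylic alcohol 2-[(tert-butyldimethylsilyloxy)methyl]-5-(2,4,5-trimethoxyphenyl)pent-1-en-3-ol, via vinyllithium 6 (not isolated)
Conditions: t-BuLi (2.0 equiv), Et2O, −78 °C; add 3, −78 °C; H2O quench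
Reagents that add atoms: none
Why: Bromine–lithium exchange followed by 1,2-addition to the aldehyde forms C5–C10, and the new carbinol centre is left racemic because step 4 erases it.

Step 4
Reactants: 7 racemic allylic alcohol
Product: 9 ethyl (Z)-4-[(tert-butyldimethylsilyloxy)methyl]-7-(2,4,5-trimethoxyphenyl)hept-4-enoate, via mixed ketene acetal 8 (not isolated)
Conditions: MeC(OEt)3 (6 equiv), EtCO2H (10 mol %), 140 °C, EtOH distilled off
Reagents that add atoms: triethyl orthoacetate, CC(OCC)(OCC)OCC
Why: Johnson–Claisen rearrangement through a chair with the arylethyl group equatorial forms C1–C2 and places C6 trans to C1 and cis to CH2OTBS (Z by CIP), the geometry a chair–chair fold needs for a trans A/B fusion.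

Step 5
Reactants: 10 (−)-8-phenylmenthol, (1R,2S,5R)-5-methyl-2-(2-phenylpropan-2-yl)cyclohexan-1-ol
Product: 11 (−)-8-phenylmenthyl propionate
Conditions: EtCOCl, Et3N, DMAP (5 mol %), CH2Cl2, 0 °C to rt
Reagents that add atoms: propionyl chloride, CCC(=O)Cl
Why: DMAP-catalysed acylation of the secondary alcohol leaves the auxiliary stereocentres untouched.

Step 6
Reactants: 11 (−)-8-phenylmenthyl propionate; 9 ethyl (Z)-heptenoate
Product: 13 β-keto ester (−)-8-phenylmenthyl (Z)-6-[(tert-butyldimethylsilyloxy)methyl]-2-methyl-3-oxo-9-(2,4,5-trimethoxyphenyl)non-6-enoate (C4 epimers), via lithium enolate 12 (not isolated)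
Conditions: LiN(iPr)2 (2.2 equiv), 11 (2.2 equiv), THF, −78 °C; add 9, −78 to 0 °C; AcOH quench; surplus 11 recovered
Reagents that add atoms: none
Why: Crossed Claisen condensation in which the hindered propionate cannot self-condense, its enolate acylates on the unhindered ethyl ester (C3–C4), and the second equivalent drives the reaction by deprotonating the product, the C4 epimer mixture being irrelevant because C4 becomes a planar radical.

Step 7
Reactants: 13 β-keto ester
Product: 16 tricyclic keto ester (−)-8-phenylmenthyl 20-(tert-butyldimethylsilyloxy)-11,12,14-trimethoxy-3-oxopodocarpa-8,11,13-trien-19-oate (4β-ester 5α-H 10β-CH2OTBS), via C4 radical 14 (not isolated), via C10 radical 15 (not isolated)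
Conditions: Mn(OAc)3·2H2O (2.2 equiv, in portions), degassed AcOH, 20 °C, 4–6 h; chromatography to a single diastereomer
Reagents that add atoms: none
Why: Proposed new method: Mn(OAc)3 oxidises the enol of 13 to the planar electrophilic C4 radical 14, which adds 6-endo through a chair to the less substituted alkene carbon C5 (ring A), and the tertiary C10 radical 15 then closes ring B on the only free ortho position C9 before a second Mn(OAc)3 re-aromatises; the dipole-opposed keto ester rotamer puts the ester axial at C4, the alkene geometry puts C6 equatorial at C5, arene attack anti to the axial ester leaves CH2OTBS axial at C10, and the cumyl phenyl ring of the (1R,2S,5R) auxiliary stacks over one face of 14 so that C5 bonds on the open face to give the 4β,5α,10β series; the closest known reaction type is the Mn(OAc)3 oxidative free-radical bicyclisation of α-methyl β-keto esters onto anisole rings that gives podocarpate skeletons with an axial ester, and what is new is the allylic silyl ether, the trimethoxyarene terminator and the use of the auxiliary for all three centres.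

Step 8
Reactants: 16 tricyclic keto ester
Product: 18 lactone 11,12,14-trimethoxypodocarpa-8,11,13-trien-19,20-olide (5α-H; C19 and C20 both β), via hydroxy ester 17 (not isolated)
Conditions: Zn dust (excess), HCl(g)-saturated Et2O, −10 to 0 °C, 2 h; filter, evaporate; TsOH·H2O (10 mol %), PhMe, 90 °C
Reagents that add atoms: none
Why: Clemmensen reduction in its cold anhydrous form removes the C3 carbonyl, the same HCl cleaves the silyl ether, and the freed C20 hydroxyl, held 1,3-diaxial to the C19 ester, closes the δ-lactone by acid-catalysed transesterification that expels auxiliary 10 for re-use, with no stereocentre touched.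

Step 9
Reactants: 18 lactone
Product: 19 styrene 11,12,14-trimethoxypodocarpa-6,8,11,13-tetraen-19,20-olide
Conditions: DDQ (1.3 equiv), anhydrous 1,4-dioxane, 90 °C
Reagents that add atoms: none
Why: DDQ benzylic dehydrogenation, in which hydride leaves C7 because the cation is stabilised by the para 12-OMe and ortho 14-OMe groups and loss of H6 gives the conjugated alkene, leaves C5 intact.

Step 10
Reactants: 19 styrene
Product: 21 hydroxyquinone 12-hydroxy-11,14-dioxopodocarpa-6,8,12-trien-19,20-olide, via triol 20 (not isolated)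
Conditions: BBr3 (4.5 equiv), CH2Cl2, −78 to 0 °C; H2O; then air, EtOAc, rt
Reagents that add atoms: none
Why: BBr3 cleaves the three aryl methyl ethers while the neopentyl lactone C–O bond resists bromide, and the 1,2,4-triol autoxidises on contact with air to the stable 2-hydroxy-1,4-quinone tautomer.

Step 11
Reactants: 21 hydroxyquinone
Product: 22 12-hydroxy-11,14-dioxoabieta-6,8,12-trien-19,20-olide
Conditions: i-PrCO2H (3 equiv), AgNO3 (0.2 equiv), (NH4)2S2O8 (1.5 equiv), MeCN/H2O 1:1, 65 °C
Reagents that add atoms: isobutyric acid, CC(C)C(=O)O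
Why: Silver-catalysed decarboxylative radical alkylation of a quinone (Jacobsen–Torssell, Minisci type), in which the nucleophilic isopropyl radical adds to C13, the only unsubstituted quinone carbon, faster than to the hindered C6 terminus of the vinyl group, and persulfate restores the quinone.

Step 12
Reactants: 22 12-hydroxy-11,14-dioxoabieta-6,8,12-trien-19,20-olide
Product: 23 target 12-acetoxy-11,14-dioxoabieta-6,8,12-trien-19,20-olide
Conditions: Ac2O, pyridine, CH2Cl2, 0 °C to rt
Reagents that add atoms: acetic anhydride, CC(=O)OC(C)=O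
Why: O-acylation of the acidic vinylogous-acid hydroxyl, the only OH in the molecule, under conditions too mild to epimerise C5.

## Compound list
1 | 1-bromo-2,4,5-trimethoxybenzene | COc1cc(OC)c(OC)cc1Br | starting material
2 | allyl alcohol | C=CCO | starting material
3 | 3-(2,4,5-trimethoxyphenyl)propanal | COc1cc(OC)c(OC)cc1CCC=O | intermediate
4 | 2-bromoprop-2-en-1-ol | OCC(Br)=C | starting material
5 | (2-bromoallyloxy)(tert-butyl)dimethylsilane | C=C(Br)CO[Si](C)(C)C(C)(C)C | intermediate
6 | 3-(tert-butyldimethylsilyloxy)prop-1-en-2-yllithium | [Li]C(=C)CO[Si](C)(C)C(C)(C)C | intermediate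
7 | rac-2-[(tert-butyldimethylsilyloxy)methyl]-5-(2,4,5-trimethoxyphenyl)pent-1-en-3-ol | COc1cc(OC)c(OC)cc1CCC(O)C(=C)CO[Si](C)(C)C(C)(C)C | intermediate
8 | 1-ethoxyvinyl ether of 7 (mixed ketene acetal) | CCOC(=C)OC(CCc1cc(OC)c(OC)cc1OC)C(=C)CO[Si](C)(C)C(C)(C)C | intermediate
9 | ethyl (Z)-4-[(tert-butyldimethylsilyloxy)methyl]-7-(2,4,5-trimethoxyphenyl)hept-4-enoate | CCOC(=O)CC/C(CO[Si](C)(C)C(C)(C)C)=C/CCc1cc(OC)c(OC)cc1OC | intermediate
10 | (−)-8-phenylmenthol (1R,2S,5R) | O[C@@H]1C[C@H](C)CC[C@H]1C(C)(C)c1ccccc1 | starting material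
11 | (−)-8-phenylmenthyl propionate | CCC(=O)O[C@@H]1C[C@H](C)CC[C@H]1C(C)(C)c1ccccc1 | intermediate
12 | lithium enolate of 11 | [Li]OC(=CC)O[C@@H]1C[C@H](C)CC[C@H]1C(C)(C)c1ccccc1 | intermediate
13 | (−)-8-phenylmenthyl (Z)-6-[(tert-butyldimethylsilyloxy)methyl]-2-methyl-3-oxo-9-(2,4,5-trimethoxyphenyl)non-6-enoate, C4 epimers | CC(C(=O)CC/C(CO[Si](C)(C)C(C)(C)C)=C/CCc1cc(OC)c(OC)cc1OC)C(=O)O[C@@H]1C[C@H](C)CC[C@H]1C(C)(C)c1ccccc1 | intermediate
14 | C4 radical of 13 | C[C](C(=O)CC/C(CO[Si](C)(C)C(C)(C)C)=C/CCc1cc(OC)c(OC)cc1OC)C(=O)O[C@@H]1C[C@H](C)CC[C@H]1C(C)(C)c1ccccc1 | intermediate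
15 | ring A closed tertiary C10 radical (4β-ester, 5α-H) | COc1cc(OC)c(OC)cc1CC[C@@H]2[C](CO[Si](C)(C)C(C)(C)C)CCC(=O)[C@]2(C)C(=O)O[C@@H]3C[C@H](C)CC[C@H]3C(C)(C)c3ccccc3 | intermediate
16 | (−)-8-phenylmenthyl 20-(tert-butyldimethylsilyloxy)-11,12,14-trimethoxy-3-oxopodocarpa-8,11,13-trien-19-oate (4β-ester, 5α-H, 10β-CH2OTBS) | COc1cc(OC)c2CC[C@H]3[C@@](C)(C(=O)O[C@@H]4C[C@H](C)CC[C@H]4C(C)(C)c4ccccc4)C(=O)CC[C@]3(CO[Si](C)(C)C(C)(C)C)c2c1OC | intermediate
17 | (−)-8-phenylmenthyl 20-hydroxy-11,12,14-trimethoxypodocarpa-8,11,13-trien-19-oate | COc1cc(OC)c2CC[C@H]3[C@@](C)(C(=O)O[C@@H]4C[C@H](C)CC[C@H]4C(C)(C)c4ccccc4)CCC[C@]3(CO)c2c1OC | intermediate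
18 | 11,12,14-trimethoxypodocarpa-8,11,13-trien-19,20-olide | COc1cc(OC)c2CC[C@H]3[C@]4(C)CCC[C@]3(COC4=O)c2c1OC | intermediate
19 | 11,12,14-trimethoxypodocarpa-6,8,11,13-tetraen-19,20-olide | COc1cc(OC)c2C=C[C@H]3[C@]4(C)CCC[C@]3(COC4=O)c2c1OC | intermediate
20 | 11,12,14-trihydroxypodocarpa-6,8,11,13-tetraen-19,20-olide | Oc1cc(O)c2C=C[C@H]3[C@]4(C)CCC[C@]3(COC4=O)c2c1O | intermediate
21 | 12-hydroxy-11,14-dioxopodocarpa-6,8,12-trien-19,20-olide | OC1=CC(=O)C2=C(C1=O)[C@]13CCC[C@](C)(C(=O)OC1)[C@@H]3C=C2 | intermediate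
22 | 12-hydroxy-11,14-dioxoabieta-6,8,12-trien-19,20-olide | OC1=C(C(C)C)C(=O)C2=C(C1=O)[C@]13CCC[C@](C)(C(=O)OC1)[C@@H]3C=C2 | intermediate
23 | 12-acetoxy-11,14-dioxoabieta-6,8,12-trien-19,20-olide (CNP0596241.1) | CC(=O)OC1=C(C(C)C)C(=O)C2=C(C1=O)[C@]13CCC[C@](C)(C(=O)OC1)[C@@H]3C=C2 | target

## Count and risks
Total steps: 12. Longest linear sequence: 10 (steps 1, 3, 4, 6, 7, 8, 9, 10, 11, 12).

**Step 7 (cascade).**
- Risks: trivalent manganese may oxidise the trimethoxyarene before the hindered keto ester enolises, closure next to the 11-OMe group is crowded, and the facial bias may be only moderate.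
- Fallback: set out from 13. Deprotonate with NaH and quench with N-chlorosuccinimide (THF, 0 °C) to obtain the α-chloro β-keto ester F1. Then generate the same C4 radical reductively with fac-Ir(ppy)3 (1 mol %), 2,6-lutidine, MeCN, blue LEDs, rt. The oxidised iridium complex is too weak an oxidant to touch the arene but re-aromatises the cyclohexadienyl radical, so the cascade is redox-neutral. It comes back to the route at 16.

**Step 8 (Clemmensen, desilylation and lactonisation in one operation).**
- Risks: the ketone next to quaternary C4 may reduce poorly or rearrange, and expulsion of the bulky auxiliary may lag.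
- Fallback: set out from 16. Treat with n-Bu4NF (THF, 50 °C) so that the C20 alkoxide lactonises first, giving the keto lactone F2. Convert the ketone with ethane-1,2-dithiol and BF3·OEt2 into the dithiolane F3. Desulfurise with Raney Ni (EtOH, reflux). It comes back at 18.

**Step 11 (late radical isopropylation).**
- Risks: the 3-unsubstituted hydroxyquinone is a modest radical acceptor, and the vinyl group or the oxidant may interfere.
- Fallback: set out from 18 and install the group by polar and cross-coupling chemistry on the arene.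
  - NBS (MeCN, 0 °C) gives the 13-bromide F4.
  - Negishi coupling with i-PrZnBr, Pd(OAc)2 and CPhos (THF, rt) gives the isopropyl arene F5.
  - DDQ (dioxane, 90 °C) gives the styrene F6.
  - BBr3 followed by air passes through the triol F7 and comes back at 22.

## Further compounds
F1 | step 7 | (−)-8-phenylmenthyl (Z)-2-chloro-6-[(tert-butyldimethylsilyloxy)methyl]-2-methyl-3-oxo-9-(2,4,5-trimethoxyphenyl)non-6-enoate | CC(Cl)(C(=O)CC/C(CO[Si](C)(C)C(C)(C)C)=C/CCc1cc(OC)c(OC)cc1OC)C(=O)O[C@@H]1C[C@H](C)CC[C@H]1C(C)(C)c1ccccc1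
F2 | step 8 | 11,12,14-trimethoxy-3-oxopodocarpa-8,11,13-trien-19,20-olide | COc1cc(OC)c2CC[C@H]3[C@]4(C)C(=O)CC[C@]3(COC4=O)c2c1OC
F3 | step 8 | 3,3-(ethane-1,2-diyldithio)-11,12,14-trimethoxypodocarpa-8,11,13-trien-19,20-olide | COc1cc(OC)c2CC[C@H]3[C@]4(C)C5(SCCS5)CC[C@]3(COC4=O)c2c1OC
F4 | step 11 | 13-bromo-11,12,14-trimethoxypodocarpa-8,11,13-trien-19,20-olide | COc1c(Br)c(OC)c2CC[C@H]3[C@]4(C)CCC[C@]3(COC4=O)c2c1OC
F5 | step 11 | 11,12,14-trimethoxyabieta-8,11,13-trien-19,20-olide | COc1c(C(C)C)c(OC)c2CC[C@H]3[C@]4(C)CCC[C@]3(COC4=O)c2c1OC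
F6 | step 11 | 11,12,14-trimethoxyabieta-6,8,11,13-tetraen-19,20-olide | COc1c(C(C)C)c(OC)c2C=C[C@H]3[C@]4(C)CCC[C@]3(COC4=O)c2c1OC
F7 | step 11 | 11,12,14-trihydroxyabieta-6,8,11,13-tetraen-19,20-olide | Oc1c(C(C)C)c(O)c2C=C[C@H]3[C@]4(C)CCC[C@]3(COC4=O)c2c1O
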